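**Plan**

- Retrosynthesis: the two benzyl groups are removed last. The depside ester bond between the ring A carbonyl and the C4 oxygen of ring B is cut next, and then the C1–C2 and C5–C6 bonds of ring B.
- Enabling feature: ring B carries the carboxyl at C1, OMe at C2, oxygen at C4 and pentyl at C6. C2–C5 with both oxygens map onto a 1,1-dimethoxy-3-silyloxybutadiene, and C1/C6 with carboxyl and pentyl map onto the α/β carbons of an oct-2-ynoate.
- Forward: the diene is made from acetyl chloride and 1,1-dichloroethene (steps 1–3) and benzyl oct-2-ynoate from the acid (step 4). Ring B is then built by Diels–Alder benzannulation (step 5), which leaves the C4 phenol free and the C2 oxygen methylated.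
- Ring A is taken from divarinol by formylation, para-selective methylation, benzylation, oxidation and activation (steps 6–10). The rings are joined by O-acylation (step 11) and both benzyl groups are removed by hydrogenolysis (step 12).
- Stereochemistry: the target has no stereocentre and no stereogenic double bond, so only regiochemistry has to be controlled (cycloaddition orientation, formylation site, which hydroxyl is methylated).

Key step: step 5

Assumption: acetyl chloride, 1,1-dichloroethene, oct-2-ynoic acid and 5-propylresorcinol are taken as purchasable, and the target is treated as achiral.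

**Route**

Step 1
Reactants: 1 acetyl chloride; 2 1,1-dichloroethene
Product: 4 4,4-dichlorobut-3-en-2-one, via 4,4,4-trichlorobutan-2-one 3 (not isolated)
Conditions: AlCl3 (1.1 equiv), CH2Cl2, 0 °C to rt; ice/aq. HCl; then steam distillation (loss of HCl)
Reagents that add atoms: none
Why: Friedel–Crafts-type acylation of the alkene CH2 terminus by the acetyl chloride–AlCl3 complex should give the β-trichloromethyl ketone, which loses HCl by E1cB elimination on distillation to give the conjugated dichlorovinyl ketone.

Step 2
Reactants: 4 4,4-dichlorobut-3-en-2-one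
Product: 6 4,4-dimethoxybut-3-en-2-one, via 4-chloro-4-methoxybut-3-en-2-one 5 (not isolated)
Conditions: NaOMe (2.2 equiv), MeOH, 0 °C to rt; distillation
Reagents that add atoms: sodium methoxide, C[O-].[Na+]
Why: Two successive conjugate addition–elimination reactions (nucleophilic vinylic substitution) of methoxide at the β-carbon of the enone should replace both chlorides and give the acyl ketene acetal.

Step 3
Reactants: 6 4,4-dimethoxybut-3-en-2-one
Product: 7 1,1-dimethoxy-3-(trimethylsilyloxy)buta-1,3-diene
Conditions: TMSCl, Et3N, ZnCl2 (cat.), toluene, 40 °C; filtration and distillation with exclusion of moisture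
Reagents that add atoms: chlorotrimethylsilane, C[Si](C)(C)Cl
Why: Soft enolisation of the methyl ketone, the only enolisable position, followed by O-silylation is the standard silyl enol ether route to Danishefsky-type silyloxydienes.

Step 4
Reactants: 8 oct-2-ynoic acid
Product: 9 benzyl oct-2-ynoate
Conditions: BnBr, KHCO3, DMF, rt
Reagents that add atoms: benzyl bromide, BrCc1ccccc1
Why: SN2 O-alkylation of the carboxylate with benzyl bromide under weakly basic bicarbonate conditions should esterify without isomerising the conjugated alkyne to an allene.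

Step 5
Reactants: 7 1,1-dimethoxy-3-(trimethylsilyloxy)buta-1,3-diene; 9 benzyl oct-2-ynoate
Product: 12 benzyl 4-hydroxy-2-methoxy-6-pentylbenzoate, via cyclohexadiene ketal cycloadduct 10 (not isolated), via aryl trimethylsilyl ether 11 (not isolated)
Conditions: 7 (2.5 equiv), xylene (or neat), 130 °C, sealed vessel; then 1 M aq. HCl, THF, rt
Reagents that add atoms: none
Why: Normal-electron-demand Diels–Alder: the HOMO of the doubly donor-substituted diene 7 adds across the LUMO of ynoate 9 in a concerted, asynchronous (4+2) cycloaddition to give cyclohexa-1,4-diene ketal 10, which aromatises by 1,4-elimination of methanol to 11 before mild acid cleaves the aryl silyl ether to phenol 12. The closest known reaction type is the benzannulation of 1,1-dialkoxy-3-silyloxybutadienes with acetylenic esters to give resorcinol monomethyl ether benzoates. Ring B closes intermolecularly as a six-membered carbocycle by (4+2) cycloaddition, with its C1–C2 and C5–C6 bonds formed in the same step. No stereocentre survives, because the two sp3 ring carbons of 10 become aromatic. The selectivity required is regiochemical: the unsubstituted CH2 terminus of 7, which has the largest HOMO coefficient owing to the 3-silyloxy and 1,1-dimethoxy donors, bonds to the electrophilic pentyl-bearing β-carbon of 9 and the ketene acetal carbon bonds to the α-carbon, so methoxy ends ortho and hydroxyl para to the ester. Excess diene and a sealed vessel should compensate for the lower dienophilicity of a β-alkyl ynoate.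

Step 6
Reactants: 13 5-propylresorcinol (divarinol)
Product: 15 2,4-dihydroxy-6-propylbenzaldehyde, via aryl iminium chloride 14 (not isolated)
Conditions: POCl3 (1.2 equiv), DMF, 0 °C to rt; then ice water, 50 °C
Reagents that add atoms: N,N-dimethylformamide, CN(C)C=O; water, O
Why: Vilsmeier–Haack formylation should occur at the ring position ortho to one hydroxyl and para to the other, as is known for orcinol and olivetol, and the iminium salt is hydrolysed to the aldehyde on aqueous work-up.

Step 7
Reactants: 15 2,4-dihydroxy-6-propylbenzaldehyde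
Product: 16 2-hydroxy-4-methoxy-6-propylbenzaldehyde
Conditions: MeI (1.05 equiv), K2CO3 (1.1 equiv), acetone, rt
Reagents that add atoms: iodomethane, CI
Why: Williamson etherification should be selective for the 4-hydroxyl, which is more acidic (para to the formyl group) and free of the intramolecular hydrogen bond that deactivates the 2-hydroxyl.

Step 8
Reactants: 16 2-hydroxy-4-methoxy-6-propylbenzaldehyde
Product: 17 2-(benzyloxy)-4-methoxy-6-propylbenzaldehyde
Conditions: BnBr, K2CO3, DMF, 60 °C
Reagents that add atoms: benzyl bromide, BrCc1ccccc1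
Why: Williamson etherification under more forcing conditions should alkylate the remaining hydrogen-bonded ortho hydroxyl, masking it for the later acylation.

Step 9
Reactants: 17 2-(benzyloxy)-4-methoxy-6-propylbenzaldehyde
Product: 18 2-(benzyloxy)-4-methoxy-6-propylbenzoic acid
Conditions: NaClO2, NaH2PO4, 2-methyl-2-butene, t-BuOH/H2O, rt
Reagents that add atoms: sodium chlorite, [Na+].[O-]Cl=O
Why: Pinnick oxidation converts the aryl aldehyde into the acid under buffered conditions, and the alkene scavenger traps HOCl so that the electron-rich ring and the benzyl ether should stay intact.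

Step 10
Reactants: 18 2-(benzyloxy)-4-methoxy-6-propylbenzoic acid
Product: 19 2-(benzyloxy)-4-methoxy-6-propylbenzoyl chloride
Conditions: (COCl)2, DMF (cat.), CH2Cl2, 0 °C to rt; concentrate and use crude
Reagents that add atoms: oxalyl chloride, O=C(Cl)C(Cl)=O
Why: Acid chloride formation through the catalytic chloroiminium species activates the doubly ortho-substituted acid under mild, non-Lewis-acidic conditions that a benzyl ether tolerates.

Step 11
Reactants: 12 benzyl 4-hydroxy-2-methoxy-6-pentylbenzoate; 19 2-(benzyloxy)-4-methoxy-6-propylbenzoyl chloride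
Product: 20 benzyl 4-{[2-(benzyloxy)-4-methoxy-6-propylbenzoyl]oxy}-2-methoxy-6-pentylbenzoate
Conditions: Et3N, DMAP (cat.), CH2Cl2, 0 °C to rt
Reagents that add atoms: none
Why: DMAP-catalysed O-acylation through the acylpyridinium ion should form the depside ester at the C4 phenol of ring B, the only free nucleophile in either partner.

Step 12
Reactants: 20 benzyl 4-{[2-(benzyloxy)-4-methoxy-6-propylbenzoyl]oxy}-2-methoxy-6-pentylbenzoate
Product: 21 4-[(2-hydroxy-4-methoxy-6-propylbenzoyl)oxy]-2-methoxy-6-pentylbenzoic acid (target)
Conditions: H2 (1 atm), 10 % Pd/C, EtOAc, rt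
Reagents that add atoms: none
Why: Catalytic hydrogenolysis over Pd/C should cleave the benzyl ester and the benzyl ether in one operation, leaving the diaryl ester, the methyl ethers and both arenes untouched.

**Compound list**

1 | acetyl chloride | CC(Cl)=O | starting material
2 | 1,1-dichloroethene | C=C(Cl)Cl | starting material
3 | 4,4,4-trichlorobutan-2-one | CC(=O)CC(Cl)(Cl)Cl | intermediate
4 | 4,4-dichlorobut-3-en-2-one | CC(=O)C=C(Cl)Cl | intermediate
5 | 4-chloro-4-methoxybut-3-en-2-one (alkene geometry not defined) | CC(=O)C=C(Cl)OC | intermediate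
6 | 4,4-dimethoxybut-3-en-2-one | CC(=O)C=C(OC)OC | intermediate
7 | 1,1-dimethoxy-3-(trimethylsilyloxy)buta-1,3-diene | COC(OC)=CC(=C)O[Si](C)(C)C | intermediate
8 | oct-2-ynoic acid | CCCCCC#CC(=O)O | starting material
9 | benzyl oct-2-ynoate | CCCCCC#CC(=O)OCc1ccccc1 | intermediate
10 | benzyl 6,6-dimethoxy-2-pentyl-4-(trimethylsilyloxy)cyclohexa-1,4-diene-1-carboxylate | CCCCCC1=C(C(=O)OCc2ccccc2)C(OC)(OC)C=C(O[Si](C)(C)C)C1 | intermediate
11 | benzyl 2-methoxy-6-pentyl-4-(trimethylsilyloxy)benzoate | CCCCCc1cc(O[Si](C)(C)C)cc(OC)c1C(=O)OCc1ccccc1 | intermediate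
12 | benzyl 4-hydroxy-2-methoxy-6-pentylbenzoate | CCCCCc1cc(O)cc(OC)c1C(=O)OCc1ccccc1 | intermediate
13 | 5-propylresorcinol (divarinol) | CCCc1cc(O)cc(O)c1 | starting material
14 | (2,4-dihydroxy-6-propylbenzylidene)dimethyliminium chloride | CCCc1cc(O)cc(O)c1C=[N+](C)C.[Cl-] | intermediate
15 | 2,4-dihydroxy-6-propylbenzaldehyde | CCCc1cc(O)cc(O)c1C=O | intermediate
16 | 2-hydroxy-4-methoxy-6-propylbenzaldehyde | CCCc1cc(OC)cc(O)c1C=O | intermediate
17 | 2-(benzyloxy)-4-methoxy-6-propylbenzaldehyde | CCCc1cc(OC)cc(OCc2ccccc2)c1C=O | intermediate
18 | 2-(benzyloxy)-4-methoxy-6-propylbenzoic acid | CCCc1cc(OC)cc(OCc2ccccc2)c1C(=O)O | intermediate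
19 | 2-(benzyloxy)-4-methoxy-6-propylbenzoyl chloride | CCCc1cc(OC)cc(OCc2ccccc2)c1C(Cl)=O | intermediate
20 | benzyl 4-{[2-(benzyloxy)-4-methoxy-6-propylbenzoyl]oxy}-2-methoxy-6-pentylbenzoate | CCCCCc1cc(OC(=O)c2c(OCc3ccccc3)cc(OC)cc2CCC)cc(OC)c1C(=O)OCc1ccccc1 | intermediate
21 | 4-[(2-hydroxy-4-methoxy-6-propylbenzoyl)oxy]-2-methoxy-6-pentylbenzoic acid | CCCCCc1cc(OC(=O)c2c(O)cc(OC)cc2CCC)cc(OC)c1C(=O)O | target

**Step count**

Total steps: 12.
Longest linear sequence: 7 steps (13 to 21 through steps 6, 7, 8, 9, 10, 11 and 12). The ring B branch from 1 takes 6 steps (steps 1, 2, 3, 5, 11 and 12).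

**Steps most likely to fail and fallbacks**

1. Step 5. The cycloaddition to a β-alkyl ynoate may be slow enough that thermal decomposition or adventitious desilylation of the diene outruns ring formation. The fallback keeps the same diene and the same two ring bonds but raises the dienophile to the aldehyde oxidation level. It sets out from 7, which is combined with commercial oct-2-ynal (CCCCCC#CC=O) in toluene at rt to 60 °C. The ynal is a much stronger dienophile with the same polarisation. The reaction should pass through 6,6-dimethoxy-2-pentyl-4-(trimethylsilyloxy)cyclohexa-1,4-diene-1-carbaldehyde F1 and, after loss of methanol, 2-methoxy-6-pentyl-4-(trimethylsilyloxy)benzaldehyde F2, giving 4-hydroxy-2-methoxy-6-pentylbenzaldehyde F3 on dilute acid work-up. Acylation of F3 with acid chloride 19 (Et3N, DMAP, CH2Cl2) should give 4-formyl-3-methoxy-5-pentylphenyl 2-(benzyloxy)-4-methoxy-6-propylbenzoate F4. Pinnick oxidation (NaClO2, NaH2PO4, 2-methyl-2-butene) should then give 4-{[2-(benzyloxy)-4-methoxy-6-propylbenzoyl]oxy}-2-methoxy-6-pentylbenzoic acid F5. Hydrogenolysis of the single benzyl ether (H2, Pd/C) brings the sequence back to the route at 21.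

2. Step 11. Acyl transfer at the doubly ortho-substituted carbonyl may be slow, so that hydrolysis of the acid chloride or loss of the ortho benzyl ether during activation in step 10 competes. The fallback sets out from 18 and avoids both the acid chloride and the bulky ortho benzyloxy group. Hydrogenolysis of 18 (H2, Pd/C, EtOAc) should give 2-hydroxy-4-methoxy-6-propylbenzoic acid F6, whose ortho hydroxyl is protected by its intramolecular hydrogen bond. Treatment of F6 and phenol 12 with trifluoroacetic anhydride in toluene at rt should form 2-hydroxy-4-methoxy-6-propylbenzoic trifluoroacetic anhydride F7 in the flask. This acylates 12 to give benzyl 4-[(2-hydroxy-4-methoxy-6-propylbenzoyl)oxy]-2-methoxy-6-pentylbenzoate F8, a mixed-anhydride condensation well established for depsides. Hydrogenolysis of the benzyl ester (H2, Pd/C) returns to the route at 21.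

3. Step 2. Methoxide may over-add to the ketene acetal (orthoester formation) or trigger oligomerisation of the dichlorovinyl ketone, lowering the supply of the diene precursor. The fallback sets out from 1 and bypasses 4. C-acylation of commercial 1,1-dimethoxyethene (C=C(OC)OC) with acetyl chloride 1 in Et2O at 0 °C in the presence of Et3N should give the acyl ketene acetal directly. It makes no new compound and comes back to the route at 6.

**Further compounds**

F1 | step 5 | 6,6-dimethoxy-2-pentyl-4-(trimethylsilyloxy)cyclohexa-1,4-diene-1-carbaldehyde | CCCCCC1=C(C=O)C(OC)(OC)C=C(O[Si](C)(C)C)C1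
F2 | step 5 | 2-methoxy-6-pentyl-4-(trimethylsilyloxy)benzaldehyde | CCCCCc1cc(O[Si](C)(C)C)cc(OC)c1C=O
F3 | step 5 | 4-hydroxy-2-methoxy-6-pentylbenzaldehyde | CCCCCc1cc(O)cc(OC)c1C=O
F4 | step 5 | 4-formyl-3-methoxy-5-pentylphenyl 2-(benzyloxy)-4-methoxy-6-propylbenzoate | CCCCCc1cc(OC(=O)c2c(OCc3ccccc3)cc(OC)cc2CCC)cc(OC)c1C=O
F5 | step 5 | 4-{[2-(benzyloxy)-4-methoxy-6-propylbenzoyl]oxy}-2-methoxy-6-pentylbenzoic acid | CCCCCc1cc(OC(=O)c2c(OCc3ccccc3)cc(OC)cc2CCC)cc(OC)c1C(=O)O
F6 | step 11 | 2-hydroxy-4-methoxy-6-propylbenzoic acid | CCCc1cc(OC)cc(O)c1C(=O)O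
F7 | step 11 | 2-hydroxy-4-methoxy-6-propylbenzoic trifluoroacetic anhydride | CCCc1cc(OC)cc(O)c1C(=O)OC(=O)C(F)(F)F
F8 | step 11 | benzyl 4-[(2-hydroxy-4-methoxy-6-propylbenzoyl)oxy]-2-methoxy-6-pentylbenzoate | CCCCCc1cc(OC(=O)c2c(O)cc(OC)cc2CCC)cc(OC)c1C(=O)OCc1ccccc1
F0 | step 2 | none | none
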